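**Retrosynthetic overview**

1. The last C–C bond is the C(sp)–C(sp2) bond of the enyne, cut by a Sonogashira disconnection into dioxane alkyne 10 and (E)-vinyl iodide 15 (distal alkyne silylated). The radical-sensitive enyne therefore enters only after the peroxide ring exists.
2. The only ring, the 1,2-dioxane O1–O2–C3–C4–C5–C6, is assembled in step 3 from three simple components (β-keto carboxylate 5, methyl but-3-enoate 6, O2) and locked as the C6 methoxy peroxyketal in step 4.
3. Enabling feature: the C6 peroxyketal is a masked γ-hydroperoxy ketone. C5 is thus the α-carbon of a C6 ketone (a radical donor after traceless loss of CO2), C3=C4 with its CH2CO2Me arm is a terminal alkene, and O1–O2 is dioxygen.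
4. Stereochemistry: C6 follows C3 under thermodynamic (anomeric) control in step 4. No known catalyst controls O2 capture at C3, so the absolute configuration is secured by resolution of the small racemic core 9 (step 5).

Key step: step 3

Assumption: the enantiomers separated in step 5 are assigned by an independent method (vibrational circular dichroism on 10, or correlation of the optical rotation of 17 with that of the natural product); all descriptors after step 5 rest on this assignment.

**Route**

Step 1
Reactants: 1 hex-5-ynoic acid; 2 Meldrum's acid (2,2-dimethyl-1,3-dioxane-4,6-dione)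
Product: 4 ethyl 3-oxooct-7-ynoate, via acyl Meldrum's acid 3 (not isolated)
Conditions: DCC (1.1 equiv), DMAP (1.2 equiv), CH2Cl2, 0 °C → rt; filter, aq. KHSO4 wash, concentrate; then EtOH, reflux
Reagents that add atoms: ethanol, CCO
Why: Carbodiimide-mediated C-acylation of Meldrum's acid followed by thermal alcoholysis (loss of acetone and CO2 through the acylketene) is the standard Meldrum's acid route to β-keto esters and leaves the terminal alkyne untouched.

Step 2
Reactants: 4 ethyl 3-oxooct-7-ynoate
Product: 5 potassium 3-oxooct-7-ynoate
Conditions: KOH (1.0 equiv, 1 M aq.), 0 °C → rt; Et2O wash; freeze-drying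
Reagents that add atoms: potassium hydroxide, [K+].[OH-]
Why: Saponification of a β-keto ester with one equivalent of cold aqueous hydroxide should give the β-keto carboxylate salt, which, unlike the free acid, does not decarboxylate and can be stored dry.

Step 3
Reactants: 5 potassium 3-oxooct-7-ynoate; 6 methyl but-3-enoate
Product: 8 methyl 2-[6-hydroxy-6-(pent-4-yn-1-yl)-1,2-dioxan-3-yl]acetate (racemic; C6 epimers), via hydroperoxy ketone 7 (not isolated)
Conditions: 6 (10 equiv), 9-mesityl-3,6-di-tert-butyl-10-phenylacridinium tetrafluoroborate (5 mol %), KH2PO4 (1.2 equiv), MeCN/H2O 9:1 (0.3 M in 5), air (1 atm), 450 nm LEDs, 15–20 °C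
Reagents that add atoms: dioxygen, O=O
Why: Proposed new method: the photoexcited acridinium (about +2 V vs SCE) oxidises the carboxylate of 5, loss of CO2 leaves the 2-oxoalkyl radical at C5, this electrophilic radical adds to the unsubstituted alkene carbon of 6 (C4–C5 bond), the secondary C3 radical captures O2 (C3–O bond), and the peroxyl radical is reduced by the acridinyl radical and protonated by KH2PO4 to hydroperoxy ketone 7, which closes the photocatalytic cycle without a stoichiometric oxidant. The closest known reaction types are the aerobic three-component peroxycyclisation of 1,3-dicarbonyl compounds with alkenes and O2 to 1,2-dioxan-3-ols (catalysed by Mn(OAc)3, trivalent manganese, or initiated at an anode) and the acridinium-photocatalysed decarboxylative oxygenation and Giese addition of carboxylates; new is a β-keto carboxylate as a traceless source of the unsubstituted α-keto radical, so that no activating group remains on C5. The 1,2-dioxane ring closes by 6-exo-trig addition of the terminal hydroperoxide oxygen of 7 to the C6 ketone (ring–chain tautomerism that lies on the side of the cyclic peroxyhemiketal). C3 is created when O2 traps a prochiral acyclic radical, so no element controls it and 8 is racemic (resolved in step 5), while the C6 hemiketal centre remains labile until step 4. The step needs the C5 radical to add to the alkene before it meets O2 and to ignore its own alkyne: the tenfold excess of the terminal alkene (3 M) against about 2 mM O2 under air should secure the first, and the slow 6-exo-dig closure of an α-keto radical the second; the acridinyl radical is too weak a reductant to cleave the O–O bond of 8.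

Step 4
Reactants: 8 methyl 2-[6-hydroxy-6-(pent-4-yn-1-yl)-1,2-dioxan-3-yl]acetate
Product: 9 rac-methyl 2-[(3S*,6R*)-6-methoxy-6-(pent-4-yn-1-yl)-1,2-dioxan-3-yl]acetate (OMe cis to CH2CO2Me)
Conditions: TsOH·H2O (5 mol %), MeOH, 3 Å molecular sieves, 0 °C → rt; NaHCO3 quench; SiO2 chromatography (removal of the 3,6-trans isomer)
Reagents that add atoms: methanol, CO
Why: Acid-catalysed ketalisation through the peroxycarbenium ion is reversible, so C6 should settle under thermodynamic control with OMe axial (anomeric effect of the ring peroxide oxygen) and both carbon substituents equatorial, which is the 3,6-cis relation of the target.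

Step 5
Reactants: 9 rac-methyl 2-[(3S*,6R*)-6-methoxy-6-(pent-4-yn-1-yl)-1,2-dioxan-3-yl]acetate
Product: 10 methyl 2-[(3S,6R)-6-methoxy-6-(pent-4-yn-1-yl)-1,2-dioxan-3-yl]acetate
Conditions: preparative supercritical-fluid chromatography, amylose tris(3,5-dimethylphenylcarbamate) stationary phase, CO2/i-PrOH
Reagents that add atoms: none
Why: Resolution by preparative enantioselective chromatography; no new stereocentre is formed, the two centres of 9 are locked relative to each other, and separation on a polysaccharide carbamate phase should deliver the (3S,6R) series as a single enantiomer.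

Step 6
Reactants: 11 dec-9-yn-1-ol
Product: 13 10-(trimethylsilyl)dec-9-yn-1-ol, via bis-silyl ether 12 (not isolated)
Conditions: n-BuLi (2.2 equiv), THF, −78 °C; TMSCl (2.4 equiv), −78 °C → rt; then 1 M HCl, rt
Reagents that add atoms: chlorotrimethylsilane, C[Si](C)(C)Cl
Why: Double deprotonation (O–H and C(sp)–H), bis-silylation and selective acid hydrolysis of the labile O–Si bond is the routine C-silylation of an ω-alkynol.

Step 7
Reactants: 13 10-(trimethylsilyl)dec-9-yn-1-ol
Product: 14 10-(trimethylsilyl)dec-9-ynal
Conditions: Dess–Martin periodinane (1.2 equiv), CH2Cl2, 0 °C → rt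
Reagents that add atoms: none
Why: Dess–Martin oxidation should convert the primary alcohol into the aldehyde without over-oxidation and without touching the silyl alkyne.

Step 8
Reactants: 14 10-(trimethylsilyl)dec-9-ynal
Product: 15 [(10E)-11-iodoundec-10-en-1-yn-1-yl]trimethylsilane
Conditions: CrCl2 (6 equiv), CHI3 (2 equiv), THF/1,4-dioxane, 0 °C → rt
Reagents that add atoms: iodoform, IC(I)I
Why: Takai olefination homologates an aldehyde to the (E)-vinyl iodide, the E geometry arising from anti elimination of the β-oxido gem-dichromium adduct, and the silyl alkyne is inert to CrCl2.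

Step 9
Reactants: 10 methyl 2-[(3S,6R)-6-methoxy-6-(pent-4-yn-1-yl)-1,2-dioxan-3-yl]acetate; 15 [(10E)-11-iodoundec-10-en-1-yn-1-yl]trimethylsilane
Product: 16 methyl 2-[(3S,6R)-6-methoxy-6-[(6E)-16-(trimethylsilyl)hexadec-6-ene-4,15-diyn-1-yl]-1,2-dioxan-3-yl]acetate
Conditions: Pd(PPh3)4 (5 mol %), CuI (10 mol %), i-Pr2NH (3 equiv), THF (degassed), rt
Reagents that add atoms: none
Why: Sonogashira coupling of a terminal alkyne with an (E)-vinyl iodide proceeds at room temperature with retention of the alkene geometry, and dialkyl peroxyketals of this kind are known to tolerate palladium-catalysed cross-coupling.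

Step 10
Reactants: 16 methyl 2-[(3S,6R)-6-methoxy-6-[(6E)-16-(trimethylsilyl)hexadec-6-ene-4,15-diyn-1-yl]-1,2-dioxan-3-yl]acetate
Product: 17 methyl 2-[(3S,6R)-6-methoxy-6-[(6E)-hexadec-6-ene-4,15-diyn-1-yl]-1,2-dioxan-3-yl]acetate (target)
Conditions: K2CO3 (0.3 equiv), MeOH, 0 °C → rt
Reagents that add atoms: none
Why: Carbonate-catalysed methanolysis of the C(sp)–Si bond is selective for the trimethylsilyl alkyne; the methyl ester cannot transesterify in methanol and the weak base should not enolise it, so the β-peroxy ester and both stereocentres should persist.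

**Compound list**

1 | hex-5-ynoic acid | C#CCCCC(=O)O | starting material
2 | Meldrum's acid (2,2-dimethyl-1,3-dioxane-4,6-dione) | CC1(C)OC(=O)CC(=O)O1 | starting material
3 | acyl Meldrum's acid: 5-(1-hydroxyhex-5-yn-1-ylidene)-2,2-dimethyl-1,3-dioxane-4,6-dione | CC1(C)OC(=O)C(=C(O)CCCC#C)C(=O)O1 | intermediate
4 | ethyl 3-oxooct-7-ynoate | CCOC(=O)CC(=O)CCCC#C | intermediate
5 | potassium 3-oxooct-7-ynoate | [K+].[O-]C(=O)CC(=O)CCCC#C | intermediate
6 | methyl but-3-enoate | COC(=O)CC=C | starting material
7 | hydroperoxy ketone: methyl 3-hydroperoxy-6-oxoundec-10-ynoate (racemic) | COC(=O)CC(OO)CCC(=O)CCCC#C | intermediate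
8 | methyl 2-[6-hydroxy-6-(pent-4-yn-1-yl)-1,2-dioxan-3-yl]acetate (racemic at C3, C6 hemiketal epimers in equilibrium; stereocentres undefined) | COC(=O)CC1CCC(O)(CCCC#C)OO1 | intermediate
9 | rac-methyl 2-[(3S*,6R*)-6-methoxy-6-(pent-4-yn-1-yl)-1,2-dioxan-3-yl]acetate (OMe cis to CH2CO2Me; both enantiomers) | C#CCCC[C@]1(OC)CC[C@@H](CC(=O)OC)OO1.C#CCCC[C@@]1(OC)CC[C@H](CC(=O)OC)OO1 | intermediate
10 | methyl 2-[(3S,6R)-6-methoxy-6-(pent-4-yn-1-yl)-1,2-dioxan-3-yl]acetate | C#CCCC[C@]1(OC)CC[C@@H](CC(=O)OC)OO1 | intermediate
11 | dec-9-yn-1-ol | C#CCCCCCCCCO | starting material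
12 | bis-silyl ether: trimethyl{[10-(trimethylsilyl)dec-9-yn-1-yl]oxy}silane | C[Si](C)(C)C#CCCCCCCCCO[Si](C)(C)C | intermediate
13 | 10-(trimethylsilyl)dec-9-yn-1-ol | C[Si](C)(C)C#CCCCCCCCCO | intermediate
14 | 10-(trimethylsilyl)dec-9-ynal | C[Si](C)(C)C#CCCCCCCCC=O | intermediate
15 | [(10E)-11-iodoundec-10-en-1-yn-1-yl]trimethylsilane | C[Si](C)(C)C#CCCCCCCC/C=C/I | intermediate
16 | methyl 2-[(3S,6R)-6-methoxy-6-[(6E)-16-(trimethylsilyl)hexadec-6-ene-4,15-diyn-1-yl]-1,2-dioxan-3-yl]acetate | C[Si](C)(C)C#CCCCCCCC/C=C/C#CCCC[C@]1(OC)CC[C@@H](CC(=O)OC)OO1 | intermediate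
17 | methyl 2-[(3S,6R)-6-methoxy-6-[(6E)-hexadec-6-ene-4,15-diyn-1-yl]-1,2-dioxan-3-yl]acetate | C#CCCCCCCC/C=C/C#CCCC[C@]1(OC)CC[C@@H](CC(=O)OC)OO1 | target

**Step count and risks**

Total steps: 10. Longest linear sequence: 7 (steps 1, 2, 3, 4, 5, 9, 10).

Steps most likely to fail:

Step 3 (Proposed new method). What may go wrong: capture of O2 by the C5 radical before it adds to the alkene; thermal, non-radical decarboxylation of protonated β-keto acid to the methyl ketone; or oxidation at the enol, so that the carboxyl group is retained on C5. The fallback uses known chemistry and makes the two bonds in separate polar steps. It sets out from 4. C-Alkylation with methyl (2E)-4-bromobut-2-enoate (K2CO3, acetone, rt) should give 1-ethyl 6-methyl (4E)-2-(hex-5-ynoyl)hex-4-enedioate F1. Krapcho dealkoxycarbonylation (LiCl, wet DMSO, 130 °C), selective for the β-keto ester, should give methyl (2E)-6-oxoundec-2-en-10-ynoate F2. Acid-catalysed peroxyketalisation (50 % aq. H2O2, Sc(OTf)3 cat., MeOH, rt) should give methyl (2E)-6-hydroperoxy-6-methoxyundec-2-en-10-ynoate F3. Amine-promoted 6-exo-trig peroxy-Michael addition (Et2NH, CF3CH2OH, rt) should then close the dioxane and come back to the route at 9, after removal of the 3,6-trans isomer on silica or its equilibration at C6 under the conditions of step 4.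

Step 4. What may go wrong: acid-induced fragmentation of the ring-opened secondary hydroperoxide (Hock-type cleavage), or incomplete equilibration at C6 that leaves much 3,6-trans ketal. The fallback sets out from 8 and alkylates the hemiketal oxygen instead of ionising C6: Me3OBF4, 2,6-di-tert-butyl-4-methylpyridine, CH2Cl2, 0 °C (Meerwein O-methylation). The C6–O bond is kept, so the axial preference of the hemiketal hydroxyl should be carried into the product. The sequence comes back at 9 after chromatography; no new compound arises on this way (F0).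

Step 9. What may go wrong: reductive cleavage of the O–O bond by triphenylphosphine or by monovalent copper and zerovalent palladium under the basic coupling conditions, and oxidative homocoupling of alkyne 10. The fallback is a copper-, amine- and phosphine-free Stille route that sets out from 10 and 15. Iodination of 10 (N-iodosuccinimide, AgNO3 cat., acetone, rt) should give methyl 2-[(3S,6R)-6-(5-iodopent-4-yn-1-yl)-6-methoxy-1,2-dioxan-3-yl]acetate F4. Stannylation of 15 away from the peroxide ((Bu3Sn)2, Pd(PPh3)4 cat., toluene, 80 °C) should give tributyl[(1E)-11-(trimethylsilyl)undec-1-en-10-yn-1-yl]stannane F5. Stille coupling of the two (PdCl2(MeCN)2, DMF, rt) should form the enyne with retention of geometry and come back to the route at 16.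

**Further compounds**

F1 | step 3 | 1-ethyl 6-methyl (4E)-2-(hex-5-ynoyl)hex-4-enedioate (racemic at C2) | CCOC(=O)C(C/C=C/C(=O)OC)C(=O)CCCC#C
F2 | step 3 | methyl (2E)-6-oxoundec-2-en-10-ynoate | COC(=O)/C=C/CCC(=O)CCCC#C
F3 | step 3 | methyl (2E)-6-hydroperoxy-6-methoxyundec-2-en-10-ynoate (racemic) | COC(=O)/C=C/CCC(OC)(OO)CCCC#C
F0 | step 4 | none | none
F4 | step 9 | methyl 2-[(3S,6R)-6-(5-iodopent-4-yn-1-yl)-6-methoxy-1,2-dioxan-3-yl]acetate | IC#CCCC[C@]1(OC)CC[C@@H](CC(=O)OC)OO1
F5 | step 9 | tributyl[(1E)-11-(trimethylsilyl)undec-1-en-10-yn-1-yl]stannane | CCCC[Sn](CCCC)(CCCC)/C=C/CCCCCCCC#C[Si](C)(C)C
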